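**Plan**

- Retrosynthesis: the eight phenols are masked as methyl ethers. The stilbene C=C on ring A (the benzene ring fused to the dihydrofuran that bears the 4-hydroxyphenyl group) is cut by phosphonate olefination. C3–C3a and O1–C2 of that dihydrofuran are cut together, giving a 4-methoxystilbene that already holds the catechol-bearing dihydrobenzofuran (fused to ring C) and ring A at its dihydro level, a cyclohexane-1,3-dione. That stilbene is cut by a Heck reaction, and C2–C3 with O1–C2 of the ring C dihydrofuran by a sulfur-ylide annulation on an ortho-quinone methide.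
- Enabling feature: in the ring O1–C2–C3–C3a–C7a, C3a lies between the oxygen-bearing carbons C4 and C7a of ring A and para to C6. In the 5,6,7-saturated form of ring A it is therefore C2 of a 1,3-dione, the only nucleophilic carbon there. C2 carries a para-oxygenated aryl group that stabilises the benzylic radical and cation on which O1 closes.
- Forward order: ring C dihydrofuran (step 4), resolution, Heck stilbene, ring A dihydrofuran by oxidative cycloaddition (step 7), aromatisation of ring A, ester to aldehyde, stilbene arm, global demethylation.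
- Stereochemistry: each dihydrofuran closes trans (anti addition then SN2 displacement in step 4; capture of the cation anti to the C3 substituent in step 7). The (2S,3S) ring is secured by chiral SFC of a bromide, the (2R,3R) ring by separating the two trans diastereomers after step 8. Both alkenes are (E), from the Heck and phosphonate reactions.

Key step: step 7

Notation: G = (2S,3S)-2-(3,4-dimethoxyphenyl)-3-(3,5-dimethoxyphenyl)-4-methoxy-2,3-dihydro-1-benzofuran-6-yl.

Assumption: the (2S,3S) ring sits para across ring C from the centres made in step 7 and is taken to give no facial bias, so both trans rings are expected and the (2R,3R) one is isolated after step 8.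

**Step 1**
Reactants: 1 4-bromo-2,6-dimethoxybenzaldehyde
Product: 2 4-bromo-2-hydroxy-6-methoxybenzaldehyde
Conditions: BCl3 (1.1 equiv), CH2Cl2, −78 to 0 °C; aq work-up
Reagents that add atoms: none
Why: Lewis-acid ether cleavage by BCl3 is directed by chelation to the formyl oxygen, so only one of the two equivalent ortho-methoxy groups is removed and the reaction stops at the hydrogen-bonded salicylaldehyde.

**Step 2**
Reactants: 2 4-bromo-2-hydroxy-6-methoxybenzaldehyde; 3 3,5-dimethoxyphenylmagnesium chloride (THF solution)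
Product: 5 5-bromo-2-[(3,5-dimethoxyphenyl)(4-methylbenzenesulfonyl)methyl]-3-methoxyphenol (racemic), via benzhydrol diol 4 (not isolated)
Conditions: 3 (2.3 equiv), THF, 0 °C to rt; aq NH4Cl; crude 4, 4-MeC6H4SO2H, CH2Cl2, rt
Reagents that add atoms: 4-methylbenzenesulfinic acid, Cc1ccc(cc1)S(=O)O
Why: Grignard 1,2-addition to the aldehyde (the first equivalent is consumed by the phenol) gives the acid-labile benzhydrol, which ionises under the mildly acidic conditions and is captured at sulfur by the sulfinate (SN1-type substitution) to give a bench-stable quinone methide precursor whose racemic stereocentre is erased in step 4.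

**Step 3**
Reactants: 6 4-(bromomethyl)-1,2-dimethoxybenzene; 7 tetrahydrothiophene
Product: 8 1-[(3,4-dimethoxyphenyl)methyl]thiolan-1-ium bromide
Conditions: acetone, rt
Reagents that add atoms: none
Why: SN2 alkylation of the sulfide by the activated benzylic bromide gives the crystalline sulfonium salt, the usual precursor of a semistabilised benzyl ylide.

**Step 4**
Reactants: 5 5-bromo-2-[(3,5-dimethoxyphenyl)(4-methylbenzenesulfonyl)methyl]-3-methoxyphenol; 8 1-[(3,4-dimethoxyphenyl)methyl]thiolan-1-ium bromide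
Product: 11 racemic trans-6-bromo-2-(3,4-dimethoxyphenyl)-3-(3,5-dimethoxyphenyl)-4-methoxy-2,3-dihydro-1-benzofuran, via ortho-quinone methide 9 (not isolated), via sulfonium ylide 10 (not isolated)
Conditions: Cs2CO3 (3 equiv), MeCN, 0 °C to rt
Reagents that add atoms: none
Why: Base-induced 1,4-elimination of sulfinate from 5 gives 9 and deprotonation of 8 gives 10, whose conjugate addition and 5-exo-tet displacement of tetrahydrothiophene by the phenoxide (sulfur-ylide [4+1] annulation) close the ring with the two aryl groups trans, through an anti arrangement in the addition and inversion in the displacement, while the absolute configuration is not controlled.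

**Step 5**
Reactants: 11 racemic trans-6-bromo-2-(3,4-dimethoxyphenyl)-3-(3,5-dimethoxyphenyl)-4-methoxy-2,3-dihydro-1-benzofuran
Product: 12 (2S,3S)-6-bromo-2-(3,4-dimethoxyphenyl)-3-(3,5-dimethoxyphenyl)-4-methoxy-2,3-dihydro-1-benzofuran
Conditions: preparative chiral SFC, amylose tris(3,5-dimethylphenylcarbamate) phase, CO2/MeOH
Reagents that add atoms: none
Why: Chromatographic resolution on a polysaccharide chiral phase is routine for neutral racemates of this kind, and the bromine atom allows the absolute configuration of the collected (2S,3S) enantiomer to be assigned by anomalous-dispersion X-ray diffraction.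

**Step 6**
Reactants: 12 (2S,3S)-6-bromo-2-(3,4-dimethoxyphenyl)-3-(3,5-dimethoxyphenyl)-4-methoxy-2,3-dihydro-1-benzofuran; 13 1-ethenyl-4-methoxybenzene
Product: 14 (2S,3S)-2-(3,4-dimethoxyphenyl)-3-(3,5-dimethoxyphenyl)-4-methoxy-6-[(E)-2-(4-methoxyphenyl)ethenyl]-2,3-dihydro-1-benzofuran
Conditions: Pd(OAc)2 (5 mol %), P(o-tol)3 (10 mol %), Et3N, DMF, 100 °C
Reagents that add atoms: none
Why: The Mizoroki–Heck reaction of the unhindered aryl bromide with the styrene proceeds by syn insertion and syn β-hydride elimination to the (E)-stilbene and leaves the two stereocentres untouched.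

**Step 7**
Reactants: 14 (2S,3S)-2-(3,4-dimethoxyphenyl)-3-(3,5-dimethoxyphenyl)-4-methoxy-6-[(E)-2-(4-methoxyphenyl)ethenyl]-2,3-dihydro-1-benzofuran; 15 ethyl 3,5-dioxocyclohexane-1-carboxylate
Product: 16 ethyl (2R,3R)-3-G-2-(4-methoxyphenyl)-4-oxo-2,3,4,5,6,7-hexahydro-1-benzofuran-6-carboxylate (both C6 epimers)
Conditions: Mn(OAc)3·2H2O (2.5 equiv), 15 (2 equiv), AcOH, 60 °C
Reagents that add atoms: none
Why: Mn(OAc)3 turns the enol of 15 into a trivalent manganese enolate and, by inner-sphere electron transfer, into the electrophilic radical at the carbon between the two carbonyl groups, which adds to the stilbene carbon of 14 that carries ring C; a second equivalent oxidises the resulting 4-methoxybenzylic radical to the cation (the O-methyl form of a para-quinone methide), on which the enol oxygen closes. The closest known reaction type is the Mn(OAc)3-mediated oxidative [3+2] cycloaddition of cyclic 1,3-diones with styrenes and stilbenes to 2-aryl-3,5,6,7-tetrahydro-1-benzofuran-4(2H)-ones. The one ring formed (O1, C2, C3, C3a, C7a) closes in a 5-exo-trig mode by attack of the enol oxygen on the benzylic cation, either of the two equivalent dione oxygens serving. C3 is fixed in the radical addition, where the (2S,3S) ring gives no facial bias, C2 is fixed in the closure with its aryl group trans to the C3 substituent (the less hindered and more stable arrangement, reached reversibly in acetic acid), and C6 forms as both epimers and is erased in step 8; the wanted (2R,3R) ring is therefore expected alongside its (2S,3S) counterpart. The step needs C–C bonding at C3a and C–O bonding at the carbon next to the 4-methoxyphenyl ring: the first is unambiguous because the dione has a single carbon between its oxygens, unlike a resorcinol ring with three nucleophilic positions, and the second follows from the para-methoxy group, which stabilises radical and cation at C2 far better than the meta-oxygenated ring C could at C3. No phenol is free in either partner, so phenoxyl dimerisation cannot compete, and the product has lost the acidic dione C–H and is inert to further oxidation.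

**Step 8**
Reactants: 16 ethyl (2R,3R)-3-G-2-(4-methoxyphenyl)-4-oxo-2,3,4,5,6,7-hexahydro-1-benzofuran-6-carboxylate (as the mixture from step 7)
Product: 18 ethyl (2R,3R)-3-G-4-hydroxy-2-(4-methoxyphenyl)-2,3-dihydro-1-benzofuran-6-carboxylate, via phenylselanyl ketone 17 (not isolated)
Conditions: LiN(iPr)2, THF, −78 °C; PhSeCl; then H2O2, pyridine, CH2Cl2, 0 °C to rt; preparative HPLC
Reagents that add atoms: none
Why: Kinetic enolisation at C5 and selenenylation give 17, whose oxidation and selenoxide syn-elimination introduce the C5–C6 double bond so that enolisation aromatises ring A (dehydrogenation by the selenoxide method); C6 ceases to be a stereocentre, C2 and C3 are not involved, and the two trans diastereomers left from step 7 are separated here, the relative configuration of the two rings being assigned by X-ray analysis of a 4-bromobenzoate of the phenol.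

**Step 9**
Reactants: 18 ethyl (2R,3R)-3-G-4-hydroxy-2-(4-methoxyphenyl)-2,3-dihydro-1-benzofuran-6-carboxylate
Product: 19 ethyl (2R,3R)-3-G-4-methoxy-2-(4-methoxyphenyl)-2,3-dihydro-1-benzofuran-6-carboxylate
Conditions: MeI, K2CO3, DMF, rt
Reagents that add atoms: iodomethane, CI
Why: Williamson O-methylation masks the hindered C4 phenol for the hydride, oxidation and base steps that follow and adds one more methyl ether to the set removed at the end.

**Step 10**
Reactants: 19 ethyl (2R,3R)-3-G-4-methoxy-2-(4-methoxyphenyl)-2,3-dihydro-1-benzofuran-6-carboxylate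
Product: 20 [(2R,3R)-3-G-4-methoxy-2-(4-methoxyphenyl)-2,3-dihydro-1-benzofuran-6-yl]methanol
Conditions: LiAlH4, THF, 0 °C
Reagents that add atoms: none
Why: Hydride reduction with LiAlH4 takes the aryl ester to the benzylic alcohol without touching aryl ethers or the dihydrobenzofuran rings.

**Step 11**
Reactants: 20 [(2R,3R)-3-G-4-methoxy-2-(4-methoxyphenyl)-2,3-dihydro-1-benzofuran-6-yl]methanol
Product: 21 (2R,3R)-3-G-4-methoxy-2-(4-methoxyphenyl)-2,3-dihydro-1-benzofuran-6-carbaldehyde
Conditions: MnO2, CH2Cl2, rt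
Reagents that add atoms: none
Why: MnO2 oxidises benzylic alcohols selectively to aldehydes and stops there, and no free phenol is present to be oxidised.

**Step 12**
Reactants: 21 (2R,3R)-3-G-4-methoxy-2-(4-methoxyphenyl)-2,3-dihydro-1-benzofuran-6-carbaldehyde; 22 diethyl [(4-methoxyphenyl)methyl]phosphonate
Product: 23 (2R,3R)-3-G-4-methoxy-2-(4-methoxyphenyl)-6-[(E)-2-(4-methoxyphenyl)ethenyl]-2,3-dihydro-1-benzofuran (octamethyl ether of the target)
Conditions: KOtBu, THF, 0 °C to rt
Reagents that add atoms: none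
Why: Horner–Wadsworth–Emmons olefination of the non-enolisable aldehyde with the benzylphosphonate anion gives the stilbene with high (E) selectivity through the preferred anti oxaphosphetane.

**Step 13**
Reactants: 23 (2R,3R)-3-G-4-methoxy-2-(4-methoxyphenyl)-6-[(E)-2-(4-methoxyphenyl)ethenyl]-2,3-dihydro-1-benzofuran
Product: 24 CNP0107857.3 (octaphenol, target)
Conditions: BBr3 (excess), CH2Cl2, −78 °C to rt; MeOH, then H2O
Reagents that add atoms: none
Why: Lewis-acid ether cleavage with BBr3 removes all eight aryl methyl ethers as is usual for permethylated resveratrol oligomers; if a benzylic C2–O bond ionises reversibly, reclosure returns the trans ring because C3 is untouched, and in this connectivity the stilbene is too far from the benzylic positions for an intramolecular Friedel–Crafts reaction.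

**Compound list**

1 | 4-bromo-2,6-dimethoxybenzaldehyde | COc1cc(Br)cc(OC)c1C=O | starting material
2 | 4-bromo-2-hydroxy-6-methoxybenzaldehyde | COc1cc(Br)cc(O)c1C=O | intermediate
3 | 3,5-dimethoxyphenylmagnesium chloride (solution in THF) | COc1cc(OC)cc([Mg]Cl)c1 | starting material
4 | 5-bromo-2-[(3,5-dimethoxyphenyl)(hydroxy)methyl]-3-methoxyphenol (racemic, not isolated) | COc1cc(OC)cc(c1)C(O)c1c(O)cc(Br)cc1OC | intermediate
5 | 5-bromo-2-[(3,5-dimethoxyphenyl)(4-methylbenzenesulfonyl)methyl]-3-methoxyphenol (racemic) | COc1cc(OC)cc(c1)C(c1c(O)cc(Br)cc1OC)S(=O)(=O)c1ccc(C)cc1 | intermediate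
6 | 4-(bromomethyl)-1,2-dimethoxybenzene | COc1ccc(CBr)cc1OC | starting material
7 | tetrahydrothiophene (thiolane) | C1CCSC1 | starting material
8 | 1-[(3,4-dimethoxyphenyl)methyl]thiolan-1-ium bromide | COc1ccc(C[S+]2CCCC2)cc1OC.[Br-] | intermediate
9 | 3-bromo-6-[(3,5-dimethoxyphenyl)methylidene]-5-methoxycyclohexa-2,4-dien-1-one (ortho-quinone methide, not isolated) | COc1cc(OC)cc(c1)C=C1C(=O)C=C(Br)C=C1OC | intermediate
10 | (3,4-dimethoxyphenyl)(thiolan-1-ium-1-yl)methanide (sulfonium ylide, not isolated) | COc1ccc([CH-][S+]2CCCC2)cc1OC | intermediate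
11 | racemic trans-6-bromo-2-(3,4-dimethoxyphenyl)-3-(3,5-dimethoxyphenyl)-4-methoxy-2,3-dihydro-1-benzofuran (both enantiomers written) | Brc1cc(OC)c2c(c1)O[C@H](c1ccc(OC)c(OC)c1)[C@H]2c1cc(OC)cc(OC)c1.Brc1cc(OC)c2c(c1)O[C@@H](c1ccc(OC)c(OC)c1)[C@@H]2c1cc(OC)cc(OC)c1 | intermediate
12 | (2S,3S)-6-bromo-2-(3,4-dimethoxyphenyl)-3-(3,5-dimethoxyphenyl)-4-methoxy-2,3-dihydro-1-benzofuran | Brc1cc(OC)c2c(c1)O[C@H](c1ccc(OC)c(OC)c1)[C@H]2c1cc(OC)cc(OC)c1 | intermediate
13 | 1-ethenyl-4-methoxybenzene (4-methoxystyrene) | COc1ccc(C=C)cc1 | starting material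
14 | (2S,3S)-2-(3,4-dimethoxyphenyl)-3-(3,5-dimethoxyphenyl)-4-methoxy-6-[(E)-2-(4-methoxyphenyl)ethenyl]-2,3-dihydro-1-benzofuran | COc1ccc(/C=C/c2cc(OC)c3c(c2)O[C@H](c2ccc(OC)c(OC)c2)[C@H]3c2cc(OC)cc(OC)c2)cc1 | intermediate
15 | ethyl 3,5-dioxocyclohexane-1-carboxylate | CCOC(=O)C1CC(=O)CC(=O)C1 | starting material
16 | ethyl (2R,3R)-3-[(2S,3S)-2-(3,4-dimethoxyphenyl)-3-(3,5-dimethoxyphenyl)-4-methoxy-2,3-dihydro-1-benzofuran-6-yl]-2-(4-methoxyphenyl)-4-oxo-2,3,4,5,6,7-hexahydro-1-benzofuran-6-carboxylate (both C6 epimers) | CCOC(=O)C1CC(=O)C2=C(C1)O[C@@H](c1ccc(OC)cc1)[C@@H]2c1cc(OC)c2c(c1)O[C@H](c1ccc(OC)c(OC)c1)[C@H]2c1cc(OC)cc(OC)c1 | intermediate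
17 | ethyl (2R,3R)-3-[(2S,3S)-2-(3,4-dimethoxyphenyl)-3-(3,5-dimethoxyphenyl)-4-methoxy-2,3-dihydro-1-benzofuran-6-yl]-2-(4-methoxyphenyl)-4-oxo-5-(phenylselanyl)-2,3,4,5,6,7-hexahydro-1-benzofuran-6-carboxylate (C5 and C6 epimers, not isolated) | CCOC(=O)C1C([Se]c3ccccc3)C(=O)C2=C(C1)O[C@@H](c1ccc(OC)cc1)[C@@H]2c1cc(OC)c2c(c1)O[C@H](c1ccc(OC)c(OC)c1)[C@H]2c1cc(OC)cc(OC)c1 | intermediate
18 | ethyl (2R,3R)-3-[(2S,3S)-2-(3,4-dimethoxyphenyl)-3-(3,5-dimethoxyphenyl)-4-methoxy-2,3-dihydro-1-benzofuran-6-yl]-4-hydroxy-2-(4-methoxyphenyl)-2,3-dihydro-1-benzofuran-6-carboxylate | CCOC(=O)c1cc(O)c2c(c1)O[C@@H](c1ccc(OC)cc1)[C@@H]2c1cc(OC)c2c(c1)O[C@H](c1ccc(OC)c(OC)c1)[C@H]2c1cc(OC)cc(OC)c1 | intermediate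
19 | ethyl (2R,3R)-3-[(2S,3S)-2-(3,4-dimethoxyphenyl)-3-(3,5-dimethoxyphenyl)-4-methoxy-2,3-dihydro-1-benzofuran-6-yl]-4-methoxy-2-(4-methoxyphenyl)-2,3-dihydro-1-benzofuran-6-carboxylate | CCOC(=O)c1cc(OC)c2c(c1)O[C@@H](c1ccc(OC)cc1)[C@@H]2c1cc(OC)c2c(c1)O[C@H](c1ccc(OC)c(OC)c1)[C@H]2c1cc(OC)cc(OC)c1 | intermediate
20 | [(2R,3R)-3-[(2S,3S)-2-(3,4-dimethoxyphenyl)-3-(3,5-dimethoxyphenyl)-4-methoxy-2,3-dihydro-1-benzofuran-6-yl]-4-methoxy-2-(4-methoxyphenyl)-2,3-dihydro-1-benzofuran-6-yl]methanol | OCc1cc(OC)c2c(c1)O[C@@H](c1ccc(OC)cc1)[C@@H]2c1cc(OC)c2c(c1)O[C@H](c1ccc(OC)c(OC)c1)[C@H]2c1cc(OC)cc(OC)c1 | intermediate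
21 | (2R,3R)-3-[(2S,3S)-2-(3,4-dimethoxyphenyl)-3-(3,5-dimethoxyphenyl)-4-methoxy-2,3-dihydro-1-benzofuran-6-yl]-4-methoxy-2-(4-methoxyphenyl)-2,3-dihydro-1-benzofuran-6-carbaldehyde | O=Cc1cc(OC)c2c(c1)O[C@@H](c1ccc(OC)cc1)[C@@H]2c1cc(OC)c2c(c1)O[C@H](c1ccc(OC)c(OC)c1)[C@H]2c1cc(OC)cc(OC)c1 | intermediate
22 | diethyl [(4-methoxyphenyl)methyl]phosphonate | CCOP(=O)(Cc1ccc(OC)cc1)OCC | starting material
23 | (2R,3R)-3-[(2S,3S)-2-(3,4-dimethoxyphenyl)-3-(3,5-dimethoxyphenyl)-4-methoxy-2,3-dihydro-1-benzofuran-6-yl]-4-methoxy-2-(4-methoxyphenyl)-6-[(E)-2-(4-methoxyphenyl)ethenyl]-2,3-dihydro-1-benzofuran | COc1ccc(/C=C/c2cc(OC)c3c(c2)O[C@@H](c2ccc(OC)cc2)[C@@H]3c2cc(OC)c3c(c2)O[C@H](c2ccc(OC)c(OC)c2)[C@H]3c2cc(OC)cc(OC)c2)cc1 | intermediate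
24 | CNP0107857.3, 4-[(2S,3S)-3-(3,5-dihydroxyphenyl)-4-hydroxy-6-[(2R,3R)-4-hydroxy-2-(4-hydroxyphenyl)-6-[(E)-2-(4-hydroxyphenyl)ethenyl]-2,3-dihydro-1-benzofuran-3-yl]-2,3-dihydro-1-benzofuran-2-yl]benzene-1,2-diol | Oc1ccc(/C=C/c2cc(O)c3c(c2)O[C@@H](c2ccc(O)cc2)[C@@H]3c2cc(O)c3c(c2)O[C@H](c2ccc(O)c(O)c2)[C@H]3c2cc(O)cc(O)c2)cc1 | target

**Step count and risks**

Total: 13 steps. Longest linear sequence: 12 steps (1 to 24 through steps 1, 2 and 4–13; step 3 makes the sulfonium salt).

Step 7. The radical addition may fail to discriminate between the two stilbene carbons, or trivalent manganese may attack the electron-rich aryl ethers of 14 faster than it turns over the dione. The fallback forms the second ring by the ylide annulation of step 4, so that C2–C3 rather than C3–C3a is made in the ring-forming event and the regiochemistry is fixed by the building blocks. It sets out from 12 and 2 and comes back to the route at 23.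

- Bromine–lithium exchange on 12 (n-BuLi, THF, −78 °C) gives [(2S,3S)-2-(3,4-dimethoxyphenyl)-3-(3,5-dimethoxyphenyl)-4-methoxy-2,3-dihydro-1-benzofuran-6-yl]lithium F1.
- F1 adds to 2, whose phenol is first deprotonated with NaH, to give the benzhydrol 5-bromo-2-[G(hydroxy)methyl]-3-methoxyphenol F2.
- 4-Methylbenzenesulfinic acid in CH2Cl2 turns this into the sulfone 5-bromo-3-methoxy-2-[G(4-methylbenzenesulfonyl)methyl]phenol F3.
- The salt 1-[(4-methoxyphenyl)methyl]thiolan-1-ium bromide F4 is made from 4-methoxybenzyl bromide and 7.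
- Cs2CO3 in MeCN converts the sulfone into the ortho-quinone methide 3-bromo-5-methoxy-6-(G-methylidene)cyclohexa-2,4-dien-1-one F5 and the salt into its ylide (4-methoxyphenyl)(thiolan-1-ium-1-yl)methanide F6.
- Their annulation as in step 4 gives (2R,3R)-6-bromo-3-G-4-methoxy-2-(4-methoxyphenyl)-2,3-dihydro-1-benzofuran F7 together with its (2S,3S) ring diastereomer. Facial control is equally absent here, so the HPLC separation is carried out at this bromide.
- Heck reaction of the bromide with 13 under the conditions of step 6 gives 23.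

Step 8. Deprotonation may be unselective, or the selenium by-products and peroxide may over-oxidise the electron-rich phenol as it forms. The fallback gives up the enolate–selenoxide sequence for a direct palladium-catalysed aerobic dehydrogenation of the cyclohexenone (Pd(OCOCF3)2, 2-(dimethylamino)pyridine, TsOH, O2, DMSO, 80 °C). A divalent palladium enolate undergoes β-hydride elimination and dioxygen is the terminal oxidant, so neither strong base nor a stoichiometric electrophile is used. It sets out from 16 and comes back at 18 without a new compound (F0).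

Step 13. The Lewis acid may ionise the benzylic C2–O bonds, with ring opening or scrambling, or HBr may add to the stilbene before all eight ethers are cleaved. The fallback opens the ethers from the methyl side by SN2 attack of a thiolate under basic conditions (NaSEt, DMF, 130 °C), where neither a benzylic cation nor acid can arise. It sets out from 23 and arrives directly at 24 without a new compound (F0).

**Further compounds**

F1 | step 7 | [(2S,3S)-2-(3,4-dimethoxyphenyl)-3-(3,5-dimethoxyphenyl)-4-methoxy-2,3-dihydro-1-benzofuran-6-yl]lithium | [Li]c1cc(OC)c2c(c1)O[C@H](c1ccc(OC)c(OC)c1)[C@H]2c1cc(OC)cc(OC)c1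
F2 | step 7 | 5-bromo-2-{[(2S,3S)-2-(3,4-dimethoxyphenyl)-3-(3,5-dimethoxyphenyl)-4-methoxy-2,3-dihydro-1-benzofuran-6-yl](hydroxy)methyl}-3-methoxyphenol | COc1cc(Br)cc(O)c1C(O)c1cc(OC)c2c(c1)O[C@H](c1ccc(OC)c(OC)c1)[C@H]2c1cc(OC)cc(OC)c1
F3 | step 7 | 5-bromo-2-{[(2S,3S)-2-(3,4-dimethoxyphenyl)-3-(3,5-dimethoxyphenyl)-4-methoxy-2,3-dihydro-1-benzofuran-6-yl](4-methylbenzenesulfonyl)methyl}-3-methoxyphenol | COc1cc(Br)cc(O)c1C(c1cc(OC)c2c(c1)O[C@H](c1ccc(OC)c(OC)c1)[C@H]2c1cc(OC)cc(OC)c1)S(=O)(=O)c1ccc(C)cc1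
F4 | step 7 | 1-[(4-methoxyphenyl)methyl]thiolan-1-ium bromide | COc1ccc(C[S+]2CCCC2)cc1.[Br-]
F5 | step 7 | 3-bromo-6-{[(2S,3S)-2-(3,4-dimethoxyphenyl)-3-(3,5-dimethoxyphenyl)-4-methoxy-2,3-dihydro-1-benzofuran-6-yl]methylidene}-5-methoxycyclohexa-2,4-dien-1-one | COC1=CC(Br)=CC(=O)C1=Cc1cc(OC)c2c(c1)O[C@H](c1ccc(OC)c(OC)c1)[C@H]2c1cc(OC)cc(OC)c1
F6 | step 7 | (4-methoxyphenyl)(thiolan-1-ium-1-yl)methanide | COc1ccc([CH-][S+]2CCCC2)cc1
F7 | step 7 | (2R,3R)-6-bromo-3-[(2S,3S)-2-(3,4-dimethoxyphenyl)-3-(3,5-dimethoxyphenyl)-4-methoxy-2,3-dihydro-1-benzofuran-6-yl]-4-methoxy-2-(4-methoxyphenyl)-2,3-dihydro-1-benzofuran | Brc1cc(OC)c2c(c1)O[C@@H](c1ccc(OC)cc1)[C@@H]2c1cc(OC)c2c(c1)O[C@H](c1ccc(OC)c(OC)c1)[C@H]2c1cc(OC)cc(OC)c1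
F0 | step 8 | none | none
F0 | step 13 | none | none
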